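**Retrosynthetic overview**

- The target is reached from its dodecamethyl ether (rings B–F methylated, ring A free) by a final global O-demethylation.
- Ring A is a phloroglucinol whose ether carbon C1 lies between the hydroxylated carbons C2 and C6, with C4–OH para. This is the pattern of a folded 6-aryloxy-3,5-dioxohexanoate, so ring A is cut at C1–C2 and closed last by Claisen attack of chain carbon C6 on the ester carbon.
- The dioxo ester comes from a methyl aryloxyacetate and the methyl acetoacetate dianion. The aryloxyacetate comes from the pentameric B–F phenol and methyl bromoacetate, so the most hindered ether oxygen is introduced by simple alkylation.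
- Rings B–F are bought as benzenes and joined from B towards F. A 2,6-dioxygenated phenoxide displaces fluoride from a fluorobenzaldehyde (rings C, D, E), and the formyl group is then converted into the next phenol. Ring F is added by Cu-catalysed O-arylation, and the ring B oxygen destined for ring A travels as a benzyl ether.
- Order of ring events: rings B, C, D, E, F are attached in that order; ring A is the only ring formed in the route, and it is formed last.

Key step: step 14

Remark: rings are lettered A (2,4,6-trihydroxyphenyl end) to F (3,4,5-trihydroxyphenyl end); the target has no stereocentre, and the dioxo ester is drawn as its triketo tautomer although enol forms will dominate.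

**Route**

Step 1
Reactants: 1 5-fluoro-1,2,3-trimethoxybenzene
Product: 3 6-fluoro-2,3,4-trimethoxybenzaldehyde, via aryllithium 2 (not isolated)
Conditions: n-BuLi, THF, −78 °C; DMF, −78 → 0 °C; aq HCl
Reagents that add atoms: N,N-dimethylformamide (DMF), CN(C)C=O
Why: Directed ortho-lithiation then formylation: the two equivalent ring hydrogens of 1 each lie between fluorine and a methoxy group, so n-BuLi at −78 °C (cold enough to prevent loss of LiF to an aryne) should give one aryllithium, which DMF formylates.

Step 2
Reactants: 4 4-hydroxy-2,6-dimethoxybenzaldehyde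
Product: 5 4-(benzyloxy)-2,6-dimethoxybenzaldehyde
Conditions: BnBr, K2CO3, DMF, 50 °C
Reagents that add atoms: benzyl bromide, BrCc1ccccc1
Why: Williamson etherification of the acidic para-formyl phenol; the benzyl ether masks the oxygen that will later carry the two-carbon starter of ring A and should survive base, peracid and copper catalysis.

Step 3
Reactants: 5 4-(benzyloxy)-2,6-dimethoxybenzaldehyde
Product: 7 4-(benzyloxy)-2,6-dimethoxyphenol (ring B phenol), via aryl formate 6 (not isolated)
Conditions: mCPBA, CH2Cl2, 0 °C → rt; aq Na2S2O3/NaHCO3 wash; K2CO3 (cat.), MeOH, rt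
Reagents that add atoms: mCPBA, OOC(=O)c1cccc(Cl)c1
Why: Baeyer–Villiger (Dakin-type) oxidation: the electron-rich 2,6-dimethoxyaryl group should migrate in the Criegee adduct in preference to hydride, and methanol transesterifies the aryl formate to free the hindered phenol while benzyl and methyl ethers stay untouched.

Step 4
Reactants: 7 4-(benzyloxy)-2,6-dimethoxyphenol; 8 4-fluoro-2,6-dimethoxybenzaldehyde
Product: 9 4-[4-(benzyloxy)-2,6-dimethoxyphenoxy]-2,6-dimethoxybenzaldehyde (B–C aldehyde)
Conditions: Cs2CO3, DMSO, Ar, 90 °C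
Reagents that add atoms: none
Why: Nucleophilic aromatic substitution (SNAr): the caesium phenoxide of 7 adds para to the formyl group of 8 at a carbon flanked only by hydrogens and fluoride leaves from the Meisenheimer adduct, so the crowded partner is the nucleophile and not the electrophile.

Step 5
Reactants: 9 B–C aldehyde
Product: 11 4-[4-(benzyloxy)-2,6-dimethoxyphenoxy]-2,6-dimethoxyphenol (B–C phenol), via ring C formate 10 (not isolated)
Conditions: mCPBA, CH2Cl2, 0 °C → rt; aq Na2S2O3/NaHCO3 wash; K2CO3 (cat.), MeOH, rt
Reagents that add atoms: mCPBA, OOC(=O)c1cccc(Cl)c1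
Why: Baeyer–Villiger oxidation and formate methanolysis as in step 3; the formyl group sits between two methoxy groups on an electron-rich ring, so aryl migration is expected, and the diaryl ether is inert to peracid.

Step 6
Reactants: 11 B–C phenol; 3 6-fluoro-2,3,4-trimethoxybenzaldehyde
Product: 12 6-{4-[4-(benzyloxy)-2,6-dimethoxyphenoxy]-2,6-dimethoxyphenoxy}-2,3,4-trimethoxybenzaldehyde (B–C–D aldehyde)
Conditions: Cs2CO3, DMSO, Ar, 110 °C
Reagents that add atoms: none
Why: SNAr at the fluoride ortho to the formyl group of 3; the methoxy group para to fluorine is the central one of three contiguous methoxy groups and is twisted out of conjugation, so it should retard the substitution only moderately.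

Step 7
Reactants: 12 B–C–D aldehyde
Product: 14 6-{4-[4-(benzyloxy)-2,6-dimethoxyphenoxy]-2,6-dimethoxyphenoxy}-2,3,4-trimethoxyphenol (B–C–D phenol), via ring D formate 13 (not isolated)
Conditions: mCPBA, CH2Cl2, 0 °C → rt; aq Na2S2O3/NaHCO3 wash; K2CO3 (cat.), MeOH, rt
Reagents that add atoms: mCPBA, OOC(=O)c1cccc(Cl)c1
Why: Baeyer–Villiger oxidation of an aldehyde flanked by an aryloxy and a methoxy group (aryl migration favoured), then formate methanolysis, which reveals the ring D phenol next to the ring C–ring D ether.

Step 8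
Reactants: 14 B–C–D phenol; 8 4-fluoro-2,6-dimethoxybenzaldehyde
Product: 15 B–C–D–E aldehyde (4-formyl-3,5-dimethoxyphenyl ether of phenol 14)
Conditions: Cs2CO3, DMSO, Ar, 100 °C
Reagents that add atoms: none
Why: SNAr as in step 4; the ring D phenoxide, flanked by an aryloxy and a methoxy group, attacks the unhindered fluoride carbon para to the formyl group of 8.

Step 9
Reactants: 15 B–C–D–E aldehyde
Product: 17 B–C–D–E phenol (4-hydroxy-3,5-dimethoxyphenyl ether of phenol 14), via ring E formate 16 (not isolated)
Conditions: mCPBA, CH2Cl2, 0 °C → rt; aq Na2S2O3/NaHCO3 wash; K2CO3 (cat.), MeOH, rt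
Reagents that add atoms: mCPBA, OOC(=O)c1cccc(Cl)c1
Why: Baeyer–Villiger oxidation and formate methanolysis as in step 3, now converting the ring E formyl group into the hindered phenol that will carry ring F.

Step 10
Reactants: 17 B–C–D–E phenol; 18 5-iodo-1,2,3-trimethoxybenzene
Product: 19 benzyl-protected B–F pentamer (3,4,5-trimethoxyphenyl ether of phenol 17)
Conditions: CuI (10 mol %), picolinic acid (20 mol %), K3PO4, DMSO, Ar, 90 °C
Reagents that add atoms: none
Why: Ullmann-type Cu-catalysed O-arylation; the CuI/picolinic acid system accepts phenols with two ortho substituents and the iodide of 18 is flanked by hydrogens, so ring F should be attached in one step.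

Step 11
Reactants: 19 benzyl-protected B–F pentamer
Product: 20 B–F pentamer phenol (free OH on ring B para to the ring C ether)
Conditions: H2 (1 atm), 10% Pd/C, EtOAc–MeOH, rt
Reagents that add atoms: none
Why: Hydrogenolysis of the benzyl ether over Pd/C; diaryl ethers and aryl methyl ethers are not reduced under these conditions.

Step 12
Reactants: 20 B–F pentamer phenol; 21 methyl bromoacetate
Product: 22 methyl 2-(B–F aryloxy)acetate
Conditions: K2CO3, acetone, reflux
Reagents that add atoms: none
Why: Williamson etherification (SN2) of the unhindered ring B phenoxide with an α-bromo ester; plain alkylation installs the oxygen that becomes the most hindered diaryl ether oxygen of the target.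

Step 13
Reactants: 22 methyl 2-(B–F aryloxy)acetate; 23 methyl acetoacetate
Product: 25 methyl 6-(B–F aryloxy)-3,5-dioxohexanoate, via acetoacetate dianion 24 (not isolated)
Conditions: 23 (2.5 equiv), LDA (5 equiv), THF, 0 °C; then 22, −78 → 0 °C; cold aq HCl to pH 4
Reagents that add atoms: none
Why: Crossed Claisen condensation: the γ-carbon of the acetoacetate dianion acylates on the activated α-aryloxy ester, the product is held as an unreactive polyenolate until the acidic quench so no second addition occurs, and the excess dianion covers the proton transfer to the product.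

Step 14
Reactants: 25 methyl 6-(B–F aryloxy)-3,5-dioxohexanoate
Product: 26 hexamer with free 2,4,6-trihydroxyphenyl ring A and rings B–F as twelve methyl ethers
Conditions: Mg(OMe)2 (4 equiv), degassed MeOH, sealed tube, 65 → 100 °C; then 1 M HCl, 0 °C
Reagents that add atoms: none
Why: Proposed new method: Mg(OMe)2 holds 25 as the magnesium chelate of its 3,5-dione and β-keto ester enolates, and proton exchange with methanol gives access to the tautomer in which C6, the CH2 between the C5 carbonyl and the aryloxy oxygen, is the carbanion; C6 adds to the ester carbon C1, methoxide leaves, and the 2-aryloxycyclohexane-1,3,5-trione so formed enolizes to the phloroglucinol, which is trapped as its magnesium phenoxide. The closest known reaction types are the Mg(OMe)2-mediated Claisen cyclization of 3,5,7-trioxoalkanoate esters to acylphloroglucinols and the strong-base Claisen (Dieckmann-type) closure of methyl 3,5-dioxohexanoate to phloroglucinol; new here is a C6 nucleophile activated by one ketone and one aryloxy group under methoxide conditions. Ring A closes in a 6-(enolexo)-exo-trig mode through the new C6–C1 bond, and no stereocentre is formed. The selectivity needed is C-acylation over O-acylation by the C5 enol oxygen, which would give the 6-(aryloxymethyl)-4-hydroxy-2-pyrone: that lactonization is reversible in Mg(OMe)2/MeOH, a medium that opens 4-hydroxy-2-pyrones to the open-chain chelates, whereas the carbocyclization ends in an aromatic ring and cannot revert. The aryloxy group is expected to acidify the C6–H bonds by several pKa units relative to a plain methyl ketone, which is what should let the C6 carbanion form under conditions that leave the unsubstituted ester open-chain. Chelation of both 1,3-dicarbonyl units by magnesium should also shield the C3 and C5 carbonyls from retro-Claisen attack by methoxide.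

Step 15
Reactants: 26 dodecamethyl ether hexamer
Product: 27 CNP0175585.0 (target hexamer with all fifteen hydroxyls free)
Conditions: BBr3 (excess), CH2Cl2, −78 °C → rt; then H2O, 0 °C
Reagents that add atoms: none
Why: BBr3 cleavage of aryl methyl ethers: each O-methyl oxygen is complexed by boron and bromide removes the methyl group by SN2, whereas the diaryl ether oxygens carry no alkyl group to be attacked, so hydrolysis of the aryl borates should release the pentadecahydroxy hexamer.

**Compound list**

1 | 5-fluoro-1,2,3-trimethoxybenzene | COc1cc(F)cc(OC)c1OC | starting material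
2 | (6-fluoro-2,3,4-trimethoxyphenyl)lithium | [Li]c1c(F)cc(OC)c(OC)c1OC | intermediate
3 | 6-fluoro-2,3,4-trimethoxybenzaldehyde | COc1cc(F)c(C=O)c(OC)c1OC | intermediate
4 | 4-hydroxy-2,6-dimethoxybenzaldehyde | COc1cc(O)cc(OC)c1C=O | starting material
5 | 4-(benzyloxy)-2,6-dimethoxybenzaldehyde | COc1cc(OCc2ccccc2)cc(OC)c1C=O | intermediate
6 | 4-(benzyloxy)-2,6-dimethoxyphenyl formate | COc1cc(OCc2ccccc2)cc(OC)c1OC=O | intermediate
7 | 4-(benzyloxy)-2,6-dimethoxyphenol (ring B phenol) | COc1cc(OCc2ccccc2)cc(OC)c1O | intermediate
8 | 4-fluoro-2,6-dimethoxybenzaldehyde | COc1cc(F)cc(OC)c1C=O | starting material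
9 | 4-[4-(benzyloxy)-2,6-dimethoxyphenoxy]-2,6-dimethoxybenzaldehyde (B–C aldehyde) | COc1cc(OCc2ccccc2)cc(OC)c1Oc1cc(OC)c(C=O)c(OC)c1 | intermediate
10 | 4-[4-(benzyloxy)-2,6-dimethoxyphenoxy]-2,6-dimethoxyphenyl formate (ring C formate) | COc1cc(OCc2ccccc2)cc(OC)c1Oc1cc(OC)c(OC=O)c(OC)c1 | intermediate
11 | 4-[4-(benzyloxy)-2,6-dimethoxyphenoxy]-2,6-dimethoxyphenol (B–C phenol) | COc1cc(OCc2ccccc2)cc(OC)c1Oc1cc(OC)c(O)c(OC)c1 | intermediate
12 | 6-{4-[4-(benzyloxy)-2,6-dimethoxyphenoxy]-2,6-dimethoxyphenoxy}-2,3,4-trimethoxybenzaldehyde (B–C–D aldehyde) | COc1cc(OCc2ccccc2)cc(OC)c1Oc1cc(OC)c(Oc2cc(OC)c(OC)c(OC)c2C=O)c(OC)c1 | intermediate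
13 | formate ester of B–C–D phenol 14 (ring D formate) | COc1cc(OCc2ccccc2)cc(OC)c1Oc1cc(OC)c(Oc2cc(OC)c(OC)c(OC)c2OC=O)c(OC)c1 | intermediate
14 | 6-{4-[4-(benzyloxy)-2,6-dimethoxyphenoxy]-2,6-dimethoxyphenoxy}-2,3,4-trimethoxyphenol (B–C–D phenol) | COc1cc(OCc2ccccc2)cc(OC)c1Oc1cc(OC)c(Oc2cc(OC)c(OC)c(OC)c2O)c(OC)c1 | intermediate
15 | B–C–D–E aldehyde: 4-formyl-3,5-dimethoxyphenyl ether of phenol 14 | COc1cc(OCc2ccccc2)cc(OC)c1Oc1cc(OC)c(Oc2cc(OC)c(OC)c(OC)c2Oc2cc(OC)c(C=O)c(OC)c2)c(OC)c1 | intermediate
16 | formate ester of B–C–D–E phenol 17 (ring E formate) | COc1cc(OCc2ccccc2)cc(OC)c1Oc1cc(OC)c(Oc2cc(OC)c(OC)c(OC)c2Oc2cc(OC)c(OC=O)c(OC)c2)c(OC)c1 | intermediate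
17 | B–C–D–E phenol: 4-hydroxy-3,5-dimethoxyphenyl ether of phenol 14 | COc1cc(OCc2ccccc2)cc(OC)c1Oc1cc(OC)c(Oc2cc(OC)c(OC)c(OC)c2Oc2cc(OC)c(O)c(OC)c2)c(OC)c1 | intermediate
18 | 5-iodo-1,2,3-trimethoxybenzene | COc1cc(I)cc(OC)c1OC | starting material
19 | benzyl-protected B–F pentamer: 3,4,5-trimethoxyphenyl ether of phenol 17 | COc1cc(OCc2ccccc2)cc(OC)c1Oc1cc(OC)c(Oc2cc(OC)c(OC)c(OC)c2Oc2cc(OC)c(Oc3cc(OC)c(OC)c(OC)c3)c(OC)c2)c(OC)c1 | intermediate
20 | B–F pentamer phenol (free OH on ring B para to the ring C ether, all other oxygens methylated) | COc1cc(O)cc(OC)c1Oc1cc(OC)c(Oc2cc(OC)c(OC)c(OC)c2Oc2cc(OC)c(Oc3cc(OC)c(OC)c(OC)c3)c(OC)c2)c(OC)c1 | intermediate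
21 | methyl bromoacetate | COC(=O)CBr | starting material
22 | methyl 2-(B–F aryloxy)acetate | COC(=O)COc1cc(OC)c(Oc2cc(OC)c(Oc3cc(OC)c(OC)c(OC)c3Oc3cc(OC)c(Oc4cc(OC)c(OC)c(OC)c4)c(OC)c3)c(OC)c2)c(OC)c1 | intermediate
23 | methyl acetoacetate | CC(=O)CC(=O)OC | starting material
24 | dilithium dianion of methyl acetoacetate | [Li+].[Li+].COC(=O)[CH-]C(=O)[CH2-] | intermediate
25 | methyl 6-(B–F aryloxy)-3,5-dioxohexanoate (key-step precursor) | COC(=O)CC(=O)CC(=O)COc1cc(OC)c(Oc2cc(OC)c(Oc3cc(OC)c(OC)c(OC)c3Oc3cc(OC)c(Oc4cc(OC)c(OC)c(OC)c4)c(OC)c3)c(OC)c2)c(OC)c1 | intermediate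
26 | hexamer with free phloroglucinol ring A, rings B–F as twelve methyl ethers | Oc1cc(O)c(Oc2cc(OC)c(Oc3cc(OC)c(Oc4cc(OC)c(OC)c(OC)c4Oc4cc(OC)c(Oc5cc(OC)c(OC)c(OC)c5)c(OC)c4)c(OC)c3)c(OC)c2)c(O)c1 | intermediate
27 | CNP0175585.0 | Oc1cc(O)c(Oc2cc(O)c(Oc3cc(O)c(Oc4cc(O)c(O)c(O)c4Oc4cc(O)c(Oc5cc(O)c(O)c(O)c5)c(O)c4)c(O)c3)c(O)c2)c(O)c1 | target

**Step count**

Total steps: 15. Longest linear sequence: 14 steps (steps 2–15, from 4); step 1 is a one-step side branch that supplies 3.

**Steps most likely to fail**

1. Step 14 (ring A Claisen closure).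
- What may go wrong: the open-chain magnesium chelate may persist without closing because too little of the C6 carbanion tautomer is populated. On forcing, O-acylation to the pyrone during acidification or methoxide-induced retro-Claisen fragmentation of the 1,3-dicarbonyl units may consume the material.
- Fallback (known chemistry, ring A bought instead of built): setting out from phenol 20, an Ullmann diaryl ether condensation with commercial 2-iodo-1,3,5-trimethoxybenzene (CuI, 2,2,6,6-tetramethylheptane-3,5-dione, Cs2CO3, NMP, 120 °C) would give the pentadecamethyl ether of the target F1. BBr3 in CH2Cl2 (−78 °C → rt, then water) would then cleave all fifteen methyl ethers, and the sequence comes back to the route at target 27. Steps 12–15 are replaced by two operations.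

2. Step 10 (Cu-catalysed attachment of ring F).
- What may go wrong: ligand exchange and reductive elimination at a phenoxide carrying two ortho-methoxy groups on a large chain may be slow, so that protodeiodination of the aryl iodide and oxidation of the electron-rich phenoxide compete.
- Fallback (the substitution–oxidation cycle used for rings C–E, then methylation): setting out from phenol 17, SNAr with 8 (Cs2CO3, DMSO, 90 °C) should give the aldehyde F2. mCPBA in CH2Cl2 would convert it into the aryl formate F3, which K2CO3/MeOH cleaves to the phenol F4. Methylation with MeI and K2CO3 in acetone then gives 19, where the route is rejoined.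

3. Step 6 (SNAr on the ring D fluoroaldehyde).
- What may go wrong: substitution at a fluoride that is ortho to the formyl group on a trimethoxylated ring may be slow enough for phenoxide oxidation or base-induced degradation of the aldehyde to take over at the temperature needed.
- Fallback (Cu-catalysed coupling in place of SNAr): setting out from phenol 11, an Ullmann-type coupling (CuI, picolinic acid, K3PO4, DMSO, 90 °C) with 6-bromo-2,3,4-trimethoxybenzaldehyde F5 should give 12 directly, where the route is rejoined. The ortho-formyl group assists the copper insertion. F5 would be prepared by Rieche formylation (Cl2CHOMe, TiCl4, CH2Cl2, 0 °C) of commercial 5-bromo-1,2,3-trimethoxybenzene, which has a single type of ring hydrogen.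

**Further compounds**

F1 | step 14 | pentadecamethyl ether of the target (ring A as 2,4,6-trimethoxyphenyl) | COc1cc(OC)c(Oc2cc(OC)c(Oc3cc(OC)c(Oc4cc(OC)c(OC)c(OC)c4Oc4cc(OC)c(Oc5cc(OC)c(OC)c(OC)c5)c(OC)c4)c(OC)c3)c(OC)c2)c(OC)c1
F2 | step 10 | benzyl-protected B–E chain carrying a 4-formyl-3,5-dimethoxyphenyl ether as ring F precursor | COc1cc(OCc2ccccc2)cc(OC)c1Oc1cc(OC)c(Oc2cc(OC)c(OC)c(OC)c2Oc2cc(OC)c(Oc3cc(OC)c(C=O)c(OC)c3)c(OC)c2)c(OC)c1
F3 | step 10 | aryl formate from Baeyer–Villiger oxidation of F2 | COc1cc(OCc2ccccc2)cc(OC)c1Oc1cc(OC)c(Oc2cc(OC)c(OC)c(OC)c2Oc2cc(OC)c(Oc3cc(OC)c(OC=O)c(OC)c3)c(OC)c2)c(OC)c1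
F4 | step 10 | phenol from methanolysis of F3 (4-hydroxy-3,5-dimethoxyphenyl ether as ring F precursor) | COc1cc(OCc2ccccc2)cc(OC)c1Oc1cc(OC)c(Oc2cc(OC)c(OC)c(OC)c2Oc2cc(OC)c(Oc3cc(OC)c(O)c(OC)c3)c(OC)c2)c(OC)c1
F5 | step 6 | 6-bromo-2,3,4-trimethoxybenzaldehyde | COc1cc(Br)c(C=O)c(OC)c1OC
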